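**Retrosynthetic overview**

- Ring A is the 3-methyltetronic acid (O1, C2=O, C3–CH3, C4–OH, C5). Its C3–C4 bond joins a propanoate α-carbon to an ester carbonyl carbon whose neighbour C5 already holds O1 and the exocyclic Z C5=C6 bond. Cutting C3–C4 gives a Z methyl 2-(propanoyloxy)alk-2-enoate, closed by Dieckmann condensation in the last step.
- That enol ester comes from O-propanoylation of a methyl 2-oxo ester, made by forming C5–C6 from a primary alkylmagnesium bromide and dimethyl oxalate; the stereocentre C7 stays β to the ketone.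
- The Z alkene C11=C12 is cut at C10–C11: B-alkyl Suzuki coupling of a Z vinyl iodide (Stork–Zhao olefination) with the 9-BBN adduct of an (S)-2-methylpent-4-enyl silyl ether, whose C7 is set by an Evans allylation.
- The bis-furan aldehyde comes from 3-bromofuran and 4-bromofuran-2-carbaldehyde by aryllithium addition, ionic deoxygenation, Negishi coupling with a zinc homoenolate and ester reduction.
- Ring order: both furan rings are bought; ring A is the only ring made and it is made last.

Key step: step 14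

Remark on the chemistry: atom labels are O1, C2 (lactone C=O), C3 (C–CH3), C4 (C–OH), C5 for ring A, then C6 (=CH), C7 (S stereocentre) to C14 along the chain, with C11=C12 the Z alkene; it is assumed that the target is isolated as the drawn 4-hydroxy tautomer and that the zinc homoenolate is bought as its THF solution.

**Route**

Step 1
Reactants: 1 3-bromofuran; 2 4-bromofuran-2-carbaldehyde
Product: 4 (4-bromofuran-2-yl)(furan-3-yl)methanol (racemic), via furan-3-yllithium 3 (not isolated)
Conditions: 1, n-BuLi, THF, −78 °C; then 2, −78 °C; aq NH4Cl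
Reagents that add atoms: none
Why: Bromine–lithium exchange on 3-bromofuran is fast at −78 °C, where the 3-lithio species does not isomerise, and its 1,2-addition to the aldehyde should outrun exchange at the ring bromide of 2; the carbinol centre forms as a racemate and is erased in step 2.

Step 2
Reactants: 4 (4-bromofuran-2-yl)(furan-3-yl)methanol
Product: 5 4-bromo-2-(furan-3-ylmethyl)furan
Conditions: Et3SiH (3 equiv), CF3CO2H, CH2Cl2, −20 → 0 °C
Reagents that add atoms: none
Why: Ionic hydrogenation (ionisation to the furan-stabilised carbocation, then hydride transfer from the silane) should remove the doubly activated hydroxyl, the silane being present before the acid so that the cation is reduced before it can alkylate another furan ring.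

Step 3
Reactants: 5 4-bromo-2-(furan-3-ylmethyl)furan; 6 (3-ethoxy-3-oxopropyl)zinc bromide
Product: 7 ethyl 3-[5-(furan-3-ylmethyl)furan-3-yl]propanoate
Conditions: Pd(OAc)2 (2 mol %), SPhos (4 mol %), THF, 50 °C
Reagents that add atoms: none
Why: Negishi sp2–sp3 coupling, in which the bulky biarylphosphine speeds oxidative addition to the electron-rich bromofuran and reductive elimination ahead of β-hydride elimination, and the zinc homoenolate tolerates its own ester.

Step 4
Reactants: 7 ethyl 3-[5-(furan-3-ylmethyl)furan-3-yl]propanoate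
Product: 8 3-[5-(furan-3-ylmethyl)furan-3-yl]propanal
Conditions: i-Bu2AlH (1.05 equiv), CH2Cl2, −78 °C; aq potassium sodium tartrate
Reagents that add atoms: none
Why: Partial hydride reduction of an ester at −78 °C stops at the aluminium hemiacetal, which releases the aldehyde only on work-up.

Step 5
Reactants: 8 3-[5-(furan-3-ylmethyl)furan-3-yl]propanal
Product: 9 2-(furan-3-ylmethyl)-4-[(3Z)-4-iodopent-3-en-1-yl]furan
Conditions: EtPPh3I, n-BuLi, THF, 20 °C; I2, −78 °C; NaN(SiMe3)2, −20 °C; then 8, −78 → −20 °C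
Reagents that add atoms: ethyltriphenylphosphonium iodide CC[P+](c1ccccc1)(c1ccccc1)c1ccccc1.[I-]; iodine II
Why: Stork–Zhao olefination, in which the non-stabilised α-iodo ylide made in the flask adds to the unbranched aldehyde under kinetic control to give the Z 2-iodoalk-2-ene (iodine cis to the chain), the geometry that step 9 turns into the Z C11=C12 alkene.

Step 6
Reactants: 10 (4R)-4-benzyl-3-propanoyl-1,3-oxazolidin-2-one; 11 3-iodoprop-1-ene
Product: 13 (4R)-4-benzyl-3-[(2S)-2-methylpent-4-enoyl]-1,3-oxazolidin-2-one, via sodium enolate 12 (not isolated)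
Conditions: NaN(SiMe3)2, THF, −78 °C; then 11, −78 → −45 °C
Reagents that add atoms: none
Why: Evans asymmetric alkylation, in which the chelated Z sodium enolate is allylated on the face away from the benzyl group of the (R)-auxiliary, which sets the future C7 as S.

Step 7
Reactants: 13 (4R)-4-benzyl-3-[(2S)-2-methylpent-4-enoyl]-1,3-oxazolidin-2-one
Product: 14 (2S)-2-methylpent-4-en-1-ol
Conditions: LiBH4, H2O (1 equiv), Et2O, 0 °C
Reagents that add atoms: none
Why: Reductive cleavage of the N-acyl oxazolidinone by borohydride at the exocyclic carbonyl should give the primary alcohol without touching the α-stereocentre and return the auxiliary.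

Step 8
Reactants: 14 (2S)-2-methylpent-4-en-1-ol
Product: 15 tert-butyl(dimethyl){[(2S)-2-methylpent-4-en-1-yl]oxy}silane
Conditions: TBSCl, imidazole, CH2Cl2, 0 → 20 °C
Reagents that add atoms: tert-butyl(chloro)dimethylsilane CC(C)(C)[Si](C)(C)Cl
Why: Silylation of the primary alcohol masks the hydroxyl against the borane and the basic coupling medium of step 9 and makes the volatile alcohol easier to handle.

Step 9
Reactants: 15 tert-butyl(dimethyl){[(2S)-2-methylpent-4-en-1-yl]oxy}silane; 9 2-(furan-3-ylmethyl)-4-[(3Z)-4-iodopent-3-en-1-yl]furan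
Product: 17 tert-butyl({(2S,6Z)-9-[5-(furan-3-ylmethyl)furan-3-yl]-2,6-dimethylnon-6-en-1-yl}oxy)dimethylsilane, via B-alkyl-9-BBN 16 (not isolated)
Conditions: 15, 9-BBN, THF, 20 °C; then 9, Pd(dppf)Cl2 (5 mol %), AsPh3, Cs2CO3, DMF/H2O, 20 °C
Reagents that add atoms: none
Why: Anti-Markovnikov hydroboration of the terminal alkene followed by B-alkyl Suzuki–Miyaura coupling, which proceeds with retention at the iodide-bearing carbon so that the new chain ends cis to the furylethyl chain (Z C11=C12); the borane is used up before 9 is added, so the furans and the vinyl iodide are not hydroborated.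

Step 10
Reactants: 17 tert-butyl({(2S,6Z)-9-[5-(furan-3-ylmethyl)furan-3-yl]-2,6-dimethylnon-6-en-1-yl}oxy)dimethylsilane
Product: 18 (2S,6Z)-9-[5-(furan-3-ylmethyl)furan-3-yl]-2,6-dimethylnon-6-en-1-ol
Conditions: Bu4NF, THF, 20 °C
Reagents that add atoms: none
Why: Fluoride-induced cleavage of the Si–O bond should free the primary alcohol, nothing else in the molecule being fluoride-labile.

Step 11
Reactants: 18 (2S,6Z)-9-[5-(furan-3-ylmethyl)furan-3-yl]-2,6-dimethylnon-6-en-1-ol
Product: 19 4-[(3Z,8S)-9-bromo-4,8-dimethylnon-3-en-1-yl]-2-(furan-3-ylmethyl)furan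
Conditions: CBr4, PPh3, 2,6-lutidine, CH2Cl2, 0 °C
Reagents that add atoms: tetrabromomethane BrC(Br)(Br)Br
Why: Appel reaction, an SN2 displacement of the alkoxyphosphonium by bromide at the primary carbon next to (not at) the stereocentre, with the lutidine buffering traces of HBr to protect the furans.

Step 12
Reactants: 19 4-[(3Z,8S)-9-bromo-4,8-dimethylnon-3-en-1-yl]-2-(furan-3-ylmethyl)furan; 20 dimethyl oxalate
Product: 22 methyl (4S,8Z)-11-[5-(furan-3-ylmethyl)furan-3-yl]-4,8-dimethyl-2-oxoundec-8-enoate, via Grignard reagent 21 (not isolated)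
Conditions: Mg (I2-activated), THF, 40 °C; then added to 20 (3 equiv), THF, −78 °C; aq NH4Cl
Reagents that add atoms: none
Why: Grignard mono-acylation of an oxalate diester, in which inverse addition to excess oxalate at −78 °C gives a chelated magnesium hemiketal that collapses to the 2-oxo ester only on quench, so that a second addition is suppressed and C7 ends β to the ketone.

Step 13
Reactants: 22 methyl (4S,8Z)-11-[5-(furan-3-ylmethyl)furan-3-yl]-4,8-dimethyl-2-oxoundec-8-enoate; 23 propanoic anhydride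
Product: 24 methyl (2Z,4S,8Z)-11-[5-(furan-3-ylmethyl)furan-3-yl]-4,8-dimethyl-2-(propanoyloxy)undeca-2,8-dienoate
Conditions: Et3N, DMAP (10 mol %), CH2Cl2, 0 → 20 °C
Reagents that add atoms: none
Why: Enol esterification of a 2-oxo ester, which can enolise only towards C6, and whose less strained enolate (C7 trans to the ester group) is trapped on oxygen by the N-acylpyridinium, so the Z enol ester should predominate.

Step 14
Reactants: 24 methyl (2Z,4S,8Z)-11-[5-(furan-3-ylmethyl)furan-3-yl]-4,8-dimethyl-2-(propanoyloxy)undeca-2,8-dienoate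
Product: 27 (5Z)-5-{(2S,6Z)-9-[5-(furan-3-ylmethyl)furan-3-yl]-2,6-dimethylnon-6-en-1-ylidene}-4-hydroxy-3-methylfuran-2(5H)-one (target), via lithium ester enolate 25 (not isolated), via lithium tetronate 26 (not isolated)
Conditions: LiN(SiMe3)2 (2.5 equiv), THF, −78 → −20 °C; then 1 M HCl, 0 °C
Reagents that add atoms: none
Why: Dieckmann (intramolecular Claisen) condensation: LiN(SiMe3)2 deprotonates the propanoate CH2 to give ester enolate 25, whose carbon C3 attacks the methyl ester carbonyl C4 on the same carbon as the acyloxy group, methoxide leaves, and the 1,3-dicarbonyl product is deprotonated at once to the stable tetronate 26, which cold acid converts into 27. The closest known reaction type is the amide-base cyclisation of α-acyloxy esters, enol esters of 2-oxo esters included, to tetronic acids and 5-ylidene tetronic acids. Ring A (O1, C2, C3, C4, C5) closes in the 5-exo-trig mode at the ester carbonyl, with the enolate double bond inside the forming ring, a strained arrangement through which this substrate class nevertheless cyclises. No stereocentre is formed: C7 is carried unchanged and the Z geometry of C5=C6 is already fixed in 24, since the only bond made is C3–C4. The step needs deprotonation at the propanoate α-carbon and not at the γ C7–H of the acrylate, and cyclisation ahead of loss of methylketene from 25; the more acidic, unhindered CH2 of an enol ester, excess base at −78 °C and the geminal position of the acceptor ester secure both.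

**Compound list**

1 | 3-bromofuran | Brc1ccoc1 | starting material
2 | 4-bromofuran-2-carbaldehyde | O=Cc1cc(Br)co1 | starting material
3 | furan-3-yllithium | [Li]c1ccoc1 | intermediate
4 | (4-bromofuran-2-yl)(furan-3-yl)methanol (racemic) | OC(c1ccoc1)c1cc(Br)co1 | intermediate
5 | 4-bromo-2-(furan-3-ylmethyl)furan | Brc1coc(Cc2ccoc2)c1 | intermediate
6 | (3-ethoxy-3-oxopropyl)zinc bromide | CCOC(=O)CC[Zn]Br | starting material
7 | ethyl 3-[5-(furan-3-ylmethyl)furan-3-yl]propanoate | CCOC(=O)CCc1coc(Cc2ccoc2)c1 | intermediate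
8 | 3-[5-(furan-3-ylmethyl)furan-3-yl]propanal | O=CCCc1coc(Cc2ccoc2)c1 | intermediate
9 | 2-(furan-3-ylmethyl)-4-[(3Z)-4-iodopent-3-en-1-yl]furan | I/C(C)=C\CCc1coc(Cc2ccoc2)c1 | intermediate
10 | (4R)-4-benzyl-3-propanoyl-1,3-oxazolidin-2-one | CCC(=O)N1[C@H](Cc2ccccc2)COC1=O | starting material
11 | 3-iodoprop-1-ene | C=CCI | starting material
12 | sodium (Z)-enolate of 10 | C/C=C(\[O-])N1[C@H](Cc2ccccc2)COC1=O.[Na+] | intermediate
13 | (4R)-4-benzyl-3-[(2S)-2-methylpent-4-enoyl]-1,3-oxazolidin-2-one | C=CC[C@H](C)C(=O)N1[C@H](Cc2ccccc2)COC1=O | intermediate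
14 | (2S)-2-methylpent-4-en-1-ol | C=CC[C@H](C)CO | intermediate
15 | tert-butyl(dimethyl){[(2S)-2-methylpent-4-en-1-yl]oxy}silane | C=CC[C@H](C)CO[Si](C)(C)C(C)(C)C | intermediate
16 | 9-[(4S)-5-{[tert-butyl(dimethyl)silyl]oxy}-4-methylpentyl]-9-borabicyclo[3.3.1]nonane | CC(C)(C)[Si](C)(C)OC[C@@H](C)CCCB1C2CCCC1CCC2 | intermediate
17 | tert-butyl({(2S,6Z)-9-[5-(furan-3-ylmethyl)furan-3-yl]-2,6-dimethylnon-6-en-1-yl}oxy)dimethylsilane | CC(C)(C)[Si](C)(C)OC[C@@H](C)CCC/C(C)=C\CCc1coc(Cc2ccoc2)c1 | intermediate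
18 | (2S,6Z)-9-[5-(furan-3-ylmethyl)furan-3-yl]-2,6-dimethylnon-6-en-1-ol | OC[C@@H](C)CCC/C(C)=C\CCc1coc(Cc2ccoc2)c1 | intermediate
19 | 4-[(3Z,8S)-9-bromo-4,8-dimethylnon-3-en-1-yl]-2-(furan-3-ylmethyl)furan | BrC[C@@H](C)CCC/C(C)=C\CCc1coc(Cc2ccoc2)c1 | intermediate
20 | dimethyl oxalate | COC(=O)C(=O)OC | starting material
21 | {(2S,6Z)-9-[5-(furan-3-ylmethyl)furan-3-yl]-2,6-dimethylnon-6-en-1-yl}magnesium bromide | Br[Mg]C[C@@H](C)CCC/C(C)=C\CCc1coc(Cc2ccoc2)c1 | intermediate
22 | methyl (4S,8Z)-11-[5-(furan-3-ylmethyl)furan-3-yl]-4,8-dimethyl-2-oxoundec-8-enoate | COC(=O)C(=O)C[C@@H](C)CCC/C(C)=C\CCc1coc(Cc2ccoc2)c1 | intermediate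
23 | propanoic anhydride | CCC(=O)OC(=O)CC | starting material
24 | methyl (2Z,4S,8Z)-11-[5-(furan-3-ylmethyl)furan-3-yl]-4,8-dimethyl-2-(propanoyloxy)undeca-2,8-dienoate | CCC(=O)O/C(C(=O)OC)=C\[C@@H](C)CCC/C(C)=C\CCc1coc(Cc2ccoc2)c1 | intermediate
25 | lithium enolate of the propanoate of 24 | [Li+].CC=C([O-])O/C(C(=O)OC)=C\[C@@H](C)CCC/C(C)=C\CCc1coc(Cc2ccoc2)c1 | intermediate
26 | lithium salt (tetronate) of 27 | [Li+].CC1=C([O-])/C(=C/[C@@H](C)CCC/C(C)=C\CCc2coc(Cc3ccoc3)c2)OC1=O | intermediate
27 | (5Z)-5-{(2S,6Z)-9-[5-(furan-3-ylmethyl)furan-3-yl]-2,6-dimethylnon-6-en-1-ylidene}-4-hydroxy-3-methylfuran-2(5H)-one | CC1=C(O)/C(=C/[C@@H](C)CCC/C(C)=C\CCc2coc(Cc3ccoc3)c2)OC1=O | target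

**Step count**

Total: 14 steps. Longest linear sequence: 11 steps (steps 1–5, then 9–14).

**Steps most likely to fail**

1. Step 14 (Dieckmann closure). Enolate 25 may fragment by loss of methylketene, because the 2-oxo ester enolate is a good leaving group. The base may also remove the γ C7–H, which would erode the stereocentre, or intermolecular Claisen condensation may compete.
Fallback, from alcohol 18 back to target 27: the C5=C6 bond is made by aldol condensation on a preformed tetronate instead.
 - Oxidation of 18 with Dess–Martin periodinane (NaHCO3, CH2Cl2) should give (2S,6Z)-9-[5-(furan-3-ylmethyl)furan-3-yl]-2,6-dimethylnon-6-enal F1, used at once at −78 °C to limit epimerisation.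
 - Addition of F1 to the C5-lithio derivative of 4-methoxy-3-methylfuran-2(5H)-one (COC1=C(C)C(=O)OC1; LiN(i-Pr)2, THF, −78 °C) should give the aldol adduct 5-{(2S,6Z)-9-[5-(furan-3-ylmethyl)furan-3-yl]-1-hydroxy-2,6-dimethylnon-6-en-1-yl}-4-methoxy-3-methylfuran-2(5H)-one F2 as a diastereomer mixture.
 - MsCl/Et3N converts it into (2S,6Z)-9-[5-(furan-3-ylmethyl)furan-3-yl]-1-(3-methoxy-4-methyl-5-oxo-2,5-dihydrofuran-2-yl)-2,6-dimethylnon-6-en-1-yl methanesulfonate F3.
 - DBU eliminates F3 to the more stable Z ylidene, (5Z)-5-{(2S,6Z)-9-[5-(furan-3-ylmethyl)furan-3-yl]-2,6-dimethylnon-6-en-1-ylidene}-4-methoxy-3-methylfuran-2(5H)-one F4.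
 - Lithium propane-1-thiolate in DMF cleaves the methyl ether and gives 27.

2. Step 5 (Stork–Zhao olefination). Iodination of the ylide may be incomplete, so that the non-iodinated alkene forms; iodo-epoxide formation and low conversion are also possible, and the Z/E selectivity may erode.
Fallback, from aldehyde 8 and silyl ether 15 back to 17: the alkene geometry is set by a Z-selective phosphonate olefination and the chain is joined at an allylic carbon.
 - Still–Gennari olefination of 8 with ethyl 2-[bis(2,2,2-trifluoroethoxy)phosphoryl]propanoate (KN(SiMe3)2, 18-crown-6, THF, −78 °C) should give ethyl (2Z)-5-[5-(furan-3-ylmethyl)furan-3-yl]-2-methylpent-2-enoate F5.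
 - i-Bu2AlH reduction gives (2Z)-5-[5-(furan-3-ylmethyl)furan-3-yl]-2-methylpent-2-en-1-ol F6, and CBr4/PPh3 gives 4-[(3Z)-5-bromo-4-methylpent-3-en-1-yl]-2-(furan-3-ylmethyl)furan F7.
 - Ozonolysis of 15 with NaBH4 work-up gives (3S)-4-{[tert-butyl(dimethyl)silyl]oxy}-3-methylbutan-1-ol F8, and CBr4/PPh3 gives [(2S)-4-bromo-2-methylbutoxy](tert-butyl)dimethylsilane F9.
 - Mg converts F9 into {(3S)-4-{[tert-butyl(dimethyl)silyl]oxy}-3-methylbutyl}magnesium bromide F10.
 - Li2CuCl4-catalysed coupling of F10 with F7 (THF, −78 → 0 °C), a substitution at the primary allylic carbon that keeps the alkene geometry, gives 17.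

3. Step 13 (enol esterification). Enolisation and acylation may proceed without geometric control, giving the E enol ester beside the Z one, or slow acylation may let the 2-oxo ester undergo aldol self-condensation.
Fallback, from 22 back to 24: the geometry is fixed on silicon first and the acyl group is then exchanged for silicon.
 - TBSOTf/Et3N (CH2Cl2, −78 → 0 °C) should convert 22 into the Z silyl enol ether methyl (2Z,4S,8Z)-2-{[tert-butyl(dimethyl)silyl]oxy}-11-[5-(furan-3-ylmethyl)furan-3-yl]-4,8-dimethylundeca-2,8-dienoate F11, which can be purified.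
 - Fluoride-catalysed exchange with propanoyl fluoride (catalytic Bu4N Ph3SiF2, THF, 0 °C) should then give 24 with the enolate geometry retained.

**Further compounds**

F1 | step 14 | (2S,6Z)-9-[5-(furan-3-ylmethyl)furan-3-yl]-2,6-dimethylnon-6-enal | O=C[C@@H](C)CCC/C(C)=C\CCc1coc(Cc2ccoc2)c1
F2 | step 14 | 5-{(2S,6Z)-9-[5-(furan-3-ylmethyl)furan-3-yl]-1-hydroxy-2,6-dimethylnon-6-en-1-yl}-4-methoxy-3-methylfuran-2(5H)-one (diastereomer mixture) | COC1=C(C)C(=O)OC1C(O)[C@@H](C)CCC/C(C)=C\CCc1coc(Cc2ccoc2)c1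
F3 | step 14 | (2S,6Z)-9-[5-(furan-3-ylmethyl)furan-3-yl]-1-(3-methoxy-4-methyl-5-oxo-2,5-dihydrofuran-2-yl)-2,6-dimethylnon-6-en-1-yl methanesulfonate (diastereomer mixture) | COC1=C(C)C(=O)OC1C(OS(C)(=O)=O)[C@@H](C)CCC/C(C)=C\CCc1coc(Cc2ccoc2)c1
F4 | step 14 | (5Z)-5-{(2S,6Z)-9-[5-(furan-3-ylmethyl)furan-3-yl]-2,6-dimethylnon-6-en-1-ylidene}-4-methoxy-3-methylfuran-2(5H)-one | COC1=C(C)C(=O)O/C1=C\[C@@H](C)CCC/C(C)=C\CCc1coc(Cc2ccoc2)c1
F5 | step 5 | ethyl (2Z)-5-[5-(furan-3-ylmethyl)furan-3-yl]-2-methylpent-2-enoate | CCOC(=O)/C(C)=C\CCc1coc(Cc2ccoc2)c1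
F6 | step 5 | (2Z)-5-[5-(furan-3-ylmethyl)furan-3-yl]-2-methylpent-2-en-1-ol | OC/C(C)=C\CCc1coc(Cc2ccoc2)c1
F7 | step 5 | 4-[(3Z)-5-bromo-4-methylpent-3-en-1-yl]-2-(furan-3-ylmethyl)furan | BrC/C(C)=C\CCc1coc(Cc2ccoc2)c1
F8 | step 5 | (3S)-4-{[tert-butyl(dimethyl)silyl]oxy}-3-methylbutan-1-ol | OCC[C@H](C)CO[Si](C)(C)C(C)(C)C
F9 | step 5 | [(2S)-4-bromo-2-methylbutoxy](tert-butyl)dimethylsilane | BrCC[C@H](C)CO[Si](C)(C)C(C)(C)C
F10 | step 5 | {(3S)-4-{[tert-butyl(dimethyl)silyl]oxy}-3-methylbutyl}magnesium bromide | Br[Mg]CC[C@H](C)CO[Si](C)(C)C(C)(C)C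
F11 | step 13 | methyl (2Z,4S,8Z)-2-{[tert-butyl(dimethyl)silyl]oxy}-11-[5-(furan-3-ylmethyl)furan-3-yl]-4,8-dimethylundeca-2,8-dienoate | CC(C)(C)[Si](C)(C)O/C(C(=O)OC)=C\[C@@H](C)CCC/C(C)=C\CCc1coc(Cc2ccoc2)c1
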